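**Plan**

Numbering: ring C1 (CH3, vinyl), C2 (isopropenyl), C3, C4 (side chain), C5, C6; chain C7 (on C4), C8 (CH2OAc), C9 (=CH), C10, C11 (CHOAc), C12 (C(CH3)2OH).
Cuts: both acetates; the Z-diol is traced back to δ-lactone 19 (ring O–C8–C7=C9–C10–C11), which is cut at C9–C10 and at O–C8 into acrylic acid 15 and epoxide 18.
Enabling feature: in 15 the carboxyl C8 and ring carbon C4 sit on C7 of a 1,1-disubstituted alkene, so the C9–H bond cis to C8 can be palladated through the carboxylate; alkylation by epoxide carbon C10 and closure of the C11 oxygen onto C8 give the six-membered lactone, which holds C8 and C10 cis (the Z alkene).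
Forward order: cyclohexenone → C4 side chain (conjugate addition, allylic C–H to ether) → C1 quaternary centre (formylation, methylation, methylenation) → C2 isopropenyl from the ring ketone → unmask the acid → join C10–C12 and close the lactone (the only ring formed) → open and acetylate.
Stereochemistry: C4 from Rh/(S)-BINAP addition; C1 from axial methylation cis to the C4 substituent; C2 from enolate protonation anti to the axial C1 methyl; C11 from methyl (S)-glycidate; alkene geometry from the palladacycle and lactone.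

Key step: step 13

Remark: 9, 10 and 20 are carried as mixtures at the one carbon left without configuration in their SMILES (the carbinol carbon of 9 and 10, the lactol carbon of 20); each of these centres is cleared in the same or the next step.

Step 1
Reactants: 1 cyclohex-2-en-1-one; 2 isopropenylboronic acid pinacol ester
Product: 3 (3S)-3-(prop-1-en-2-yl)cyclohexan-1-one
Conditions: [RhCl(cod)]2 (2.5 mol%), (S)-BINAP (6 mol%), KOH (0.5 equiv), dioxane/H2O 10:1, 50 °C
Reagents that add atoms: none
Why: Hayashi–Miyaura rhodium-catalysed asymmetric 1,4-addition, in which the alkenyl–rhodium–BINAP species adds to one enantioface of the enone and water protonates the rhodium enolate; (S)-BINAP is expected to give the 3S ketone, the sense seen with aryl- and alkenylboron reagents, and this sets C4 of the target.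

Step 2
Reactants: 3 (3S)-3-(prop-1-en-2-yl)cyclohexan-1-one
Product: 4 (3S)-3-(3-chloroprop-1-en-2-yl)cyclohexan-1-one
Conditions: NaOCl (aq), CeCl3·7H2O, CH2Cl2/H2O, 0 °C → rt
Reagents that add atoms: sodium hypochlorite, [Na+].[O-]Cl
Why: Ene-type allylic chlorination by electrophilic chlorine, in which chlorine adds to the terminal CH2 and a proton is lost from the methyl group rather than the ring methine, as in the chlorination of the isopropenyl group of carvone; the stereocentre is not involved.

Step 3
Reactants: 4 (3S)-3-(3-chloroprop-1-en-2-yl)cyclohexan-1-one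
Product: 5 (3S)-3-[3-(4-methoxyphenoxy)prop-1-en-2-yl]cyclohexan-1-one
Conditions: 4-methoxyphenol, K2CO3, NaI (cat.), acetone, 55 °C
Reagents that add atoms: 4-methoxyphenol, COc1ccc(O)cc1
Why: Williamson ether synthesis on a 2-substituted allyl chloride (SN2 and SN2′ give the same product); the weakly basic phenoxide leaves the ketone un-enolised, which avoids intramolecular C-alkylation, and the aryl ether masks the future C8 oxygen against enolates, organolithiums and ylides.

Step 4
Reactants: 5 (3S)-3-[3-(4-methoxyphenoxy)prop-1-en-2-yl]cyclohexan-1-one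
Product: 6 (2Z,5S)-2-(hydroxymethylidene)-5-[3-(4-methoxyphenoxy)prop-1-en-2-yl]cyclohexan-1-one
Conditions: NaH, HCO2Et, EtOH (cat.), THF, 0 °C → rt; aq. HCl work-up
Reagents that add atoms: ethyl formate, CCOC=O
Why: Crossed Claisen condensation (formylation) under equilibrating conditions puts the formyl group on the less hindered α-methylene, the one remote from the side chain (the future C1), and the product is drained from the equilibrium as its sodium salt.

Step 5
Reactants: 6 (2Z,5S)-2-(hydroxymethylidene)-5-[3-(4-methoxyphenoxy)prop-1-en-2-yl]cyclohexan-1-one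
Product: 7 (1R,4S)-1-methyl-4-[3-(4-methoxyphenoxy)prop-1-en-2-yl]-2-oxocyclohexane-1-carbaldehyde
Conditions: MeI, K2CO3, acetone, rt
Reagents that add atoms: iodomethane, CI
Why: C-Alkylation of the β-keto aldehyde enolate with the soft electrophile MeI; the enolate ring is a half-chair with the side chain equatorial, and stereoelectronically preferred axial attack should put the new methyl group cis to that side chain (the C1 configuration of the target, the same facial preference as in alkylations of 5-substituted cyclohexanone enolates), with the minor epimer to be removed at this stage.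

Step 6
Reactants: 7 (1R,4S)-1-methyl-4-[3-(4-methoxyphenoxy)prop-1-en-2-yl]-2-oxocyclohexane-1-carbaldehyde
Product: 8 (2R,5S)-2-ethenyl-2-methyl-5-[3-(4-methoxyphenoxy)prop-1-en-2-yl]cyclohexan-1-one
Conditions: Ph3PCH3Br, KN(SiMe3)2 (1.05 equiv ylide), THF, −78 → 0 °C
Reagents that add atoms: methyltriphenylphosphonium bromide, C[P+](c1ccccc1)(c1ccccc1)c1ccccc1.[Br-]
Why: Wittig methylenation, in which one equivalent of ylide should take the aldehyde in preference to the α-quaternary ketone; the quaternary centre cannot epimerise.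

Step 7
Reactants: 8 (2R,5S)-2-ethenyl-2-methyl-5-[3-(4-methoxyphenoxy)prop-1-en-2-yl]cyclohexan-1-one
Product: 10 1-{(2R,5S)-2-ethenyl-1-hydroxy-2-methyl-5-[3-(4-methoxyphenoxy)prop-1-en-2-yl]cyclohexyl}ethan-1-one, via ethoxyvinyl carbinol 9 (not isolated)
Conditions: ethyl vinyl ether, t-BuLi, THF, −78 → 0 °C; add 8, −78 → −20 °C; then 0.5 M HCl, THF/H2O, 0 °C
Reagents that add atoms: ethyl vinyl ether, C=COCC; water, O
Why: Addition of 1-ethoxyvinyllithium, an acetyl anion equivalent, to the ketone followed by mild acid hydrolysis of the enol ether, the sequence used to turn hindered 17-oxo steroids into 17-hydroxy-20-ketones; the configuration of the new carbinol centre does not matter.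

Step 8
Reactants: 10 1-{(2R,5S)-2-ethenyl-1-hydroxy-2-methyl-5-[3-(4-methoxyphenoxy)prop-1-en-2-yl]cyclohexyl}ethan-1-one
Product: 11 1-{(1S,2R,5S)-2-ethenyl-2-methyl-5-[3-(4-methoxyphenoxy)prop-1-en-2-yl]cyclohexyl}ethan-1-one
Conditions: SmI2 (3 equiv), MeOH (10 equiv), THF, −78 → 0 °C
Reagents that add atoms: none
Why: Reduction of an α-hydroxy ketone by divalent samarium (electron transfer, loss of hydroxide, second electron) gives the samarium enolate exocyclic to C2, which methanol should protonate from the face anti to the axial C1 methyl; this places acetyl equatorial (trans to vinyl, cis to the C4 side chain), which is also the more stable epimer, as for 20-oxopregnanes next to their angular methyl group.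

Step 9
Reactants: 11 1-{(1S,2R,5S)-2-ethenyl-2-methyl-5-[3-(4-methoxyphenoxy)prop-1-en-2-yl]cyclohexyl}ethan-1-one
Product: 12 1-methoxy-4-({2-[(1S,3R,4R)-4-ethenyl-4-methyl-3-(prop-1-en-2-yl)cyclohexyl]prop-2-en-1-yl}oxy)benzene
Conditions: Ph3PCH3Br, KOt-Bu, THF, 0 °C → reflux
Reagents that add atoms: methyltriphenylphosphonium bromide, C[P+](c1ccccc1)(c1ccccc1)c1ccccc1.[Br-]
Why: Wittig methylenation of a hindered methyl ketone under forcing conditions; the acetyl epimer present is the one favoured both kinetically and at equilibrium, so the basic ylide should not erode C2.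

Step 10
Reactants: 12 1-methoxy-4-({2-[(1S,3R,4R)-4-ethenyl-4-methyl-3-(prop-1-en-2-yl)cyclohexyl]prop-2-en-1-yl}oxy)benzene
Product: 13 2-[(1S,3R,4R)-4-ethenyl-4-methyl-3-(prop-1-en-2-yl)cyclohexyl]prop-2-en-1-ol
Conditions: (NH4)2Ce(NO3)6 (2.5 equiv), MeCN/H2O 4:1, 0 °C
Reagents that add atoms: none
Why: Oxidative removal of a p-methoxyphenyl ether by tetravalent cerium, in which the arene is oxidised, water adds at the ipso carbon and the hemiketal collapses to benzoquinone and the free allylic alcohol; the three isolated alkenes should not be oxidised at 0 °C.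

Step 11
Reactants: 13 2-[(1S,3R,4R)-4-ethenyl-4-methyl-3-(prop-1-en-2-yl)cyclohexyl]prop-2-en-1-ol
Product: 15 2-[(1S,3R,4R)-4-ethenyl-4-methyl-3-(prop-1-en-2-yl)cyclohexyl]prop-2-enoic acid, via enal 14 (not isolated)
Conditions: TEMPO (10 mol%), PhI(OAc)2 (1.1 equiv), CH2Cl2, rt; then t-BuOH, 2-methylbut-2-ene, NaClO2, NaH2PO4, H2O, 0 °C → rt
Reagents that add atoms: sodium chlorite, [Na+].[O-]Cl=O
Why: Oxoammonium (TEMPO/PhI(OAc)2) oxidation of the allylic alcohol to the 2-substituted acrolein and Pinnick oxidation of that enal in the same flask; 2-methylbut-2-ene traps the hypochlorous acid that would otherwise chlorinate the isopropenyl group.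

Step 12
Reactants: 16 methyl (2S)-oxirane-2-carboxylate
Product: 18 2-[(2S)-oxiran-2-yl]propan-2-ol, via epoxy ketone 17 (not isolated)
Conditions: MeLi (2.1 equiv), THF, −78 °C; AcOH quench at −78 °C
Reagents that add atoms: methyllithium, [Li]C
Why: Double addition of methyllithium to the ester through the ketone; at −78 °C the carbonyl groups react far faster than the epoxide, no bond to the stereocentre is made or broken and its C–H is not enolisable, so the S configuration passes into C11, and the cold acidic quench forestalls Payne rearrangement of the tertiary alkoxide.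

Step 13
Reactants: 15 2-[(1S,3R,4R)-4-ethenyl-4-methyl-3-(prop-1-en-2-yl)cyclohexyl]prop-2-enoic acid; 18 2-[(2S)-oxiran-2-yl]propan-2-ol
Product: 19 (6S)-3-[(1S,3R,4R)-4-ethenyl-4-methyl-3-(prop-1-en-2-yl)cyclohexyl]-6-(2-hydroxypropan-2-yl)-5,6-dihydro-2H-pyran-2-one
Conditions: Pd(OAc)2 (10 mol%), N-acetyl-L-tert-leucine (20 mol%), KOAc (1.0 equiv), 18 (2.0 equiv), (CF3)2CHOH, 60 °C
Reagents that add atoms: none
Why: Proposed new method: the potassium carboxylate of 15 binds Pd(OAc)2 and, by carboxylate-assisted concerted metalation–deprotonation, palladates the one C9–H bond that lies cis to C8, giving a five-membered alkenyl palladacycle of divalent palladium; its C9–Pd bond opens the coordinated epoxide at the unsubstituted carbon C10 in an SN2-type, redox-neutral step, protonolysis frees the catalyst, and the C11 hydroxyl then closes onto C8 (6-exo-trig lactonisation with loss of water). The closest known reaction type is the Pd(OAc)2-catalysed, carboxylate-directed ortho C–H alkylation of benzoic acids with terminal epoxides to 3,4-dihydroisocoumarins under the same KOAc/hexafluoroisopropanol conditions; here the alkenyl C–H bond of an acrylic acid takes the place of the aryl C–H bond. No stereocentre is created: C11 keeps the S configuration of 18 because only the C10–O bond is broken, and the C7=C9 geometry is dictated by the palladacycle and then held by the lactone ring, which places C8 and C10 cis. The step needs site selectivity for C9–H over the allylic C4–H and the other alkenes, and attack at C10 rather than C11; the first should be secured by the geometry of the five-membered palladacycle and by the absence of any oxidant that could turn over Wacker-type or allylic oxidation of the vinyl and isopropenyl groups, the second by the steric bias of the tertiary carbinol at C12. The mono-protected amino acid ligand is included to speed the metalation so that it outruns O-alkylation of the carboxylate by the epoxide.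

Step 14
Reactants: 19 (6S)-3-[(1S,3R,4R)-4-ethenyl-4-methyl-3-(prop-1-en-2-yl)cyclohexyl]-6-(2-hydroxypropan-2-yl)-5,6-dihydro-2H-pyran-2-one
Product: 21 (2Z,5S)-2-[(1S,3R,4R)-4-ethenyl-4-methyl-3-(prop-1-en-2-yl)cyclohexyl]-6-methylhept-2-ene-1,5,6-triol, via lactol 20 (not isolated)
Conditions: i-Bu2AlH (5 equiv), CH2Cl2, −78 → 0 °C; aq. potassium sodium tartrate work-up
Reagents that add atoms: none
Why: 1,2-Reduction of the α,β-unsaturated lactone by the Lewis-acidic aluminium hydride, through the lactol to the allylic 1,5-diol; conjugate reduction is not expected, so the C7=C9 bond keeps the Z geometry imposed by the ring and C11 is untouched.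

Step 15
Reactants: 21 (2Z,5S)-2-[(1S,3R,4R)-4-ethenyl-4-methyl-3-(prop-1-en-2-yl)cyclohexyl]-6-methylhept-2-ene-1,5,6-triol
Product: 22 (2Z,5S)-2-[(1S,3R,4R)-4-ethenyl-4-methyl-3-(prop-1-en-2-yl)cyclohexyl]-6-hydroxy-6-methylhept-2-ene-1,5-diyl diacetate
Conditions: Ac2O (2.5 equiv), pyridine, DMAP (5 mol%), CH2Cl2, 0 °C → rt
Reagents that add atoms: acetic anhydride, CC(=O)OC(C)=O
Why: Acylation with DMAP catalysis esterifies the primary allylic and the secondary hydroxyl groups, while the tertiary hydroxyl is too hindered to react under these conditions.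

**Compound list**

1 | cyclohex-2-en-1-one | O=C1C=CCCC1 | starting material
2 | isopropenylboronic acid pinacol ester | CC(=C)B1OC(C)(C)C(C)(C)O1 | starting material
3 | (3S)-3-(prop-1-en-2-yl)cyclohexan-1-one | CC(=C)[C@H]1CCCC(=O)C1 | intermediate
4 | (3S)-3-(3-chloroprop-1-en-2-yl)cyclohexan-1-one | ClCC(=C)[C@H]1CCCC(=O)C1 | intermediate
5 | (3S)-3-[3-(4-methoxyphenoxy)prop-1-en-2-yl]cyclohexan-1-one | COc1ccc(OCC(=C)[C@H]2CCCC(=O)C2)cc1 | intermediate
6 | (2Z,5S)-2-(hydroxymethylidene)-5-[3-(4-methoxyphenoxy)prop-1-en-2-yl]cyclohexan-1-one (chelated enol of the β-keto aldehyde) | COc1ccc(OCC(=C)[C@H]2CC/C(=C/O)C(=O)C2)cc1 | intermediate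
7 | (1R,4S)-1-methyl-4-[3-(4-methoxyphenoxy)prop-1-en-2-yl]-2-oxocyclohexane-1-carbaldehyde (methyl cis to the side chain) | O=C[C@@]1(C)CC[C@H](C(=C)COc2ccc(OC)cc2)CC1=O | intermediate
8 | (2R,5S)-2-ethenyl-2-methyl-5-[3-(4-methoxyphenoxy)prop-1-en-2-yl]cyclohexan-1-one | C=C[C@@]1(C)CC[C@H](C(=C)COc2ccc(OC)cc2)CC1=O | intermediate
9 | (2R,5S)-2-ethenyl-1-(1-ethoxyethenyl)-2-methyl-5-[3-(4-methoxyphenoxy)prop-1-en-2-yl]cyclohexan-1-ol (not isolated; carbinol epimers) | C=C[C@@]1(C)CC[C@H](C(=C)COc2ccc(OC)cc2)CC1(O)C(=C)OCC | intermediate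
10 | 1-{(2R,5S)-2-ethenyl-1-hydroxy-2-methyl-5-[3-(4-methoxyphenoxy)prop-1-en-2-yl]cyclohexyl}ethan-1-one (carbinol epimers) | C=C[C@@]1(C)CC[C@H](C(=C)COc2ccc(OC)cc2)CC1(O)C(C)=O | intermediate
11 | 1-{(1S,2R,5S)-2-ethenyl-2-methyl-5-[3-(4-methoxyphenoxy)prop-1-en-2-yl]cyclohexyl}ethan-1-one (acetyl trans to vinyl) | C=C[C@@]1(C)CC[C@H](C(=C)COc2ccc(OC)cc2)C[C@@H]1C(C)=O | intermediate
12 | 1-methoxy-4-({2-[(1S,3R,4R)-4-ethenyl-4-methyl-3-(prop-1-en-2-yl)cyclohexyl]prop-2-en-1-yl}oxy)benzene | C=C[C@@]1(C)CC[C@H](C(=C)COc2ccc(OC)cc2)C[C@@H]1C(=C)C | intermediate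
13 | 2-[(1S,3R,4R)-4-ethenyl-4-methyl-3-(prop-1-en-2-yl)cyclohexyl]prop-2-en-1-ol | C=C[C@@]1(C)CC[C@H](C(=C)CO)C[C@@H]1C(=C)C | intermediate
14 | 2-[(1S,3R,4R)-4-ethenyl-4-methyl-3-(prop-1-en-2-yl)cyclohexyl]prop-2-enal (not isolated) | C=C[C@@]1(C)CC[C@H](C(=C)C=O)C[C@@H]1C(=C)C | intermediate
15 | 2-[(1S,3R,4R)-4-ethenyl-4-methyl-3-(prop-1-en-2-yl)cyclohexyl]prop-2-enoic acid | C=C[C@@]1(C)CC[C@H](C(=C)C(=O)O)C[C@@H]1C(=C)C | intermediate
16 | methyl (2S)-oxirane-2-carboxylate (methyl (S)-glycidate) | COC(=O)[C@@H]1CO1 | starting material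
17 | 1-[(2S)-oxiran-2-yl]ethan-1-one (not isolated) | CC(=O)[C@@H]1CO1 | intermediate
18 | 2-[(2S)-oxiran-2-yl]propan-2-ol | CC(C)(O)[C@@H]1CO1 | intermediate
19 | (6S)-3-[(1S,3R,4R)-4-ethenyl-4-methyl-3-(prop-1-en-2-yl)cyclohexyl]-6-(2-hydroxypropan-2-yl)-5,6-dihydro-2H-pyran-2-one | C=C[C@@]1(C)CC[C@H](C2=CC[C@@H](C(C)(C)O)OC2=O)C[C@@H]1C(=C)C | intermediate
20 | (6S)-3-[(1S,3R,4R)-4-ethenyl-4-methyl-3-(prop-1-en-2-yl)cyclohexyl]-6-(2-hydroxypropan-2-yl)-5,6-dihydro-2H-pyran-2-ol (not isolated; anomers) | C=C[C@@]1(C)CC[C@H](C2=CC[C@@H](C(C)(C)O)OC2O)C[C@@H]1C(=C)C | intermediate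
21 | (2Z,5S)-2-[(1S,3R,4R)-4-ethenyl-4-methyl-3-(prop-1-en-2-yl)cyclohexyl]-6-methylhept-2-ene-1,5,6-triol | C=C[C@@]1(C)CC[C@H](/C(=C/C[C@H](O)C(C)(C)O)CO)C[C@@H]1C(=C)C | intermediate
22 | (2Z,5S)-2-[(1S,3R,4R)-4-ethenyl-4-methyl-3-(prop-1-en-2-yl)cyclohexyl]-6-hydroxy-6-methylhept-2-ene-1,5-diyl diacetate | C=C[C@@]1(C)CC[C@H](/C(=C/C[C@H](OC(C)=O)C(C)(C)O)COC(C)=O)C[C@@H]1C(=C)C | target

**Step count and risks**

Total: 15 steps. Longest linear sequence: 14 steps (steps 1–11 and 13–15); step 12 is a one-step branch.

Steps most likely to fail: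

1. Step 13 (proposed new method). The vinylic C–H palladation may be slow or absent because the ring vinyl and isopropenyl groups tie up the catalyst. The carboxylate may be O-alkylated by the epoxide, or the epoxide may open or rearrange in the acidic fluorinated alcohol before C–C bond formation. The fallback uses known chemistry, sets out from 15 and 18 and returns at 19. Opening of 18 at its terminal carbon with vinylmagnesium bromide and catalytic CuI would give (3S)-2-methylhex-5-ene-2,3-diol F1. Yamaguchi esterification of 15 with the secondary hydroxyl of F1 (2,4,6-trichlorobenzoyl chloride, Et3N, DMAP) would give (3S)-2-hydroxy-2-methylhex-5-en-3-yl 2-[(1S,3R,4R)-4-ethenyl-4-methyl-3-(prop-1-en-2-yl)cyclohexyl]prop-2-enoate F2. Ring-closing metathesis of F2 with second-generation Grubbs catalyst in hot toluene, between the acrylate alkene and the terminal alkene, would close the same lactone 19; the six-membered ring again fixes the alkene geometry and C11 comes unchanged from 18.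

2. Step 5. Facial discrimination in the methylation may be low (small electrophile, early transition state) and O-methylation may compete, so C1 could be set with a poor ratio. The fallback replaces substrate control by reagent control, sets out from 5 and returns at 7. Carbomethoxylation of 5 (NaH, dimethyl carbonate) would give methyl (4S)-4-[3-(4-methoxyphenoxy)prop-1-en-2-yl]-2-oxocyclohexane-1-carboxylate F3. Methylation of this β-keto ester with MeI under a cinchona-derived chiral quaternary ammonium phase-transfer catalyst, chosen to match the substrate bias, would give methyl (1S,4S)-1-methyl-4-[3-(4-methoxyphenoxy)prop-1-en-2-yl]-2-oxocyclohexane-1-carboxylate F4. Reduction with LiAlH4 would give (2R,5S)-2-(hydroxymethyl)-2-methyl-5-[3-(4-methoxyphenoxy)prop-1-en-2-yl]cyclohexan-1-ol F5, and double Swern oxidation of F5 would give 7.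

3. Step 7. The basic vinyllithium may enolise the hindered α-quaternary ketone instead of adding to it, and the tertiary ketol may undergo acyloin-type rearrangement during hydrolysis. The fallback sets out from 8 and returns at 11, bypassing 9 and 10. Van Leusen reductive cyanation of 8 (TosMIC, KOt-Bu, EtOH, DME) would give (2R,5S)-2-ethenyl-2-methyl-5-[3-(4-methoxyphenoxy)prop-1-en-2-yl]cyclohexane-1-carbonitrile F6 as a mixture of epimers at the nitrile carbon. Addition of MeLi and acidic hydrolysis of the imine, followed by NaOMe/MeOH equilibration toward the equatorial acetyl epimer with recycling of the minor one, would lead to 11; here C2 rests on thermodynamic rather than kinetic control.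

**Further compounds**

F1 | step 13 | (3S)-2-methylhex-5-ene-2,3-diol | C=CC[C@H](O)C(C)(C)O
F2 | step 13 | (3S)-2-hydroxy-2-methylhex-5-en-3-yl 2-[(1S,3R,4R)-4-ethenyl-4-methyl-3-(prop-1-en-2-yl)cyclohexyl]prop-2-enoate | C=C[C@@]1(C)CC[C@H](C(=C)C(=O)O[C@@H](CC=C)C(C)(C)O)C[C@@H]1C(=C)C
F3 | step 5 | methyl (4S)-4-[3-(4-methoxyphenoxy)prop-1-en-2-yl]-2-oxocyclohexane-1-carboxylate | COC(=O)C1CC[C@H](C(=C)COc2ccc(OC)cc2)CC1=O
F4 | step 5 | methyl (1S,4S)-1-methyl-4-[3-(4-methoxyphenoxy)prop-1-en-2-yl]-2-oxocyclohexane-1-carboxylate | COC(=O)[C@@]1(C)CC[C@H](C(=C)COc2ccc(OC)cc2)CC1=O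
F5 | step 5 | (2R,5S)-2-(hydroxymethyl)-2-methyl-5-[3-(4-methoxyphenoxy)prop-1-en-2-yl]cyclohexan-1-ol | OC[C@@]1(C)CC[C@H](C(=C)COc2ccc(OC)cc2)CC1O
F6 | step 7 | (2R,5S)-2-ethenyl-2-methyl-5-[3-(4-methoxyphenoxy)prop-1-en-2-yl]cyclohexane-1-carbonitrile | C=C[C@@]1(C)CC[C@H](C(=C)COc2ccc(OC)cc2)CC1C#N
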